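**Remark.** TBS = tert-butyldimethylsilyl, TBSO = tert-butyldimethylsilyloxy. C2 of 23 (first formed in betaine 22) is the only stereocentre met on the route; it forms as a racemate and is erased in step 13, so no stereocontrol is planned.

## Structural features

The target is an achiral 2-arylbenzofuran whose benzofuran (locants O1, C2, C3, C3a, C4–C7, C7a) is built on a phloroglucinol ring: hydroxyls on C4 and C6, O1 on C7a, and on C7, between O1 and the C6 hydroxyl, a 2-methylbut-3-en-2-yl (1,1-dimethylallyl) group held through a quaternary carbon. C2 is bonded to C5' of a 7'-hydroxy-2,2-dimethylchroman (locants O1', C2'–C4', C4a', C5'–C8', C8a'), so the linking bond has the ring methylene C4' on the neighbouring carbon C4a'. There is no stereocentre, hence none stand next to each other, and every problem is one of regiochemistry and functional-group tolerance. The fragile features are the three free phenols on very electron-rich rings, which oxidise in air, above all as phenoxides; the terminal alkene on a quaternary carbon ortho to two oxygens, across which acid would add a neighbouring hydroxyl and which hydrogenation would saturate; the electron-rich furan C2=C3 bond; and the oxidisable benzylic methylene C4'. The real difficulty is the fully substituted phloroglucinol ring: a tertiary allyl group must sit on the one carbon flanked by two oxygens, which in practice only an aryl prenyl ether rearrangement delivers. Of the two oxygens ortho to C3a, the one next to C7 must become the furan oxygen. The key step uses the fact that C3 is an unsubstituted CH on C3a, ortho to the oxygen-bearing C7a: O1–C7a–C3a–C3 is the skeleton of an ortho-quinone methide, which accepts C2, already carrying the chroman, as a one-carbon unit.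

## Logic of the disconnections

25 from 24. The three O–Si bonds are cut last, so the phenols stay masked through base and oxidant. The forward step needs a buffered fluoride source, so that the triphenoxide never stands in air, and no strong acid, which would add the C6 hydroxyl across the neighbouring alkene.

24 from 23. The C2=C3 double bond is taken back to the dihydrofuran. This brings the furan to the oxidation level at which a four-atom plus one-carbon union is possible and leaves only a disposable stereocentre at C2. The forward step must abstract hydride from C3 faster than from C4'.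

23 from 8 and 19. C2–C3 and O1–C2 are cut. This opens the furan and halves the molecule into two arenes of similar size, each with one benzylic carbon: 8 holds O1, C7a, C3a and C3 as a latent quinone methide (20), and 19 holds C2 as a latent ylide (21), with 22 as the link. The gain is full convergence without a metal-catalysed coupling at the hindered C2–C5' junction. The forward step demands that 20 meet 21 and not itself, and that the free hydroxyl of 8 be the one between the benzylic carbon and the quaternary carbon, since only that oxygen may become O1.

8 from 5. The C–S bond is cut and the benzylic carbon raised to the aldehyde level (through 7 and 6). A formyl group fixes this carbon between two oxygens without ambiguity, and its hydrogen bond later tells the two ortho hydroxyls apart. The forward step must stop the reduction at 6 and ionise 6 to 7 with an acid mild enough for aryl silyl ethers and the alkene.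

5 from 4. Two O–Si bonds are cut. The demand is a silylation that spares the one hydroxyl that is both chelated to the formyl oxygen and flanked by the quaternary carbon.

4 from 3. The aryl–C(quaternary) bond is cut by a retro-Claisen step to an allyl ether with allylic transposition. The ether is placed on the oxygen para to the formyl carbon: its two ortho positions are equivalent by symmetry and its para position is blocked, so neither a regiochemical choice nor a productive para (Claisen–Cope) shift exists. An ether on either other oxygen would leave a para C–H open. The demand is a thermal step that the free phenols tolerate.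

3 from 1 and 2. One O–C bond is cut. The demand is mono-etherification at the only hydroxyl not hydrogen-bonded to the formyl group.

19 from 15 (through 18, 17 and 16). The C–S bond, the C–Br bond, two benzylic C–H bonds (back to the ester) and one O–Si bond are removed in turn. The ester is the form in which the benzylic carbon survives Lewis acid and cross-coupling. The forward steps must be neutral enough for an aryl silyl ether.

15 from 13. The O1'–C2' bond of the pyran and two O–CH3 bonds are cut (14 lies between). Only one of the two ring oxygens is within reach of the side chain, so a single chroman can form. The demand is a Lewis acid that cleaves aryl methyl ethers yet leaves the methyl ester.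

13 from 10 and 11, and 10 from 9. The C4a'–C4' aryl–alkyl bond is cut (12 is the boron intermediate). It delivers C4', C3', C2' and both methyl groups at once at the right oxidation level, and demands cross-coupling at a bromide with two ortho substituents. The C–Br bond of 10 is placed by the two methoxy groups: para to one, ortho to the other, and less hindered than the position between them.

## Other disconnections considered

Alternative 1: The cut is C4a'–C5', with O1'–C2' to follow, which unrolls the benzene ring of the chroman into the open-chain trione A2. In the forward sense, aqueous NaHCO3 would make the terminal ketone α-carbon of A2 (the future C4a', already carrying the prenyl chain) add to the benzofuranyl ketone carbon. Dehydration and enolisation would give the prenylated resorcinol A1; acid would then close the pyran ring and fluoride would remove the silyl groups.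
- In favour: the sequence is biomimetic, the chain fixes where both oxygens, the prenyl group and the benzofuran sit on the new ring, and only one hydroxyl of A1 is next to the prenyl group, so only one chroman can form.
- Against: the ring made is the easy one, whose pattern is available from a cheap benzoate, while the hard half (the benzofuran with its tertiary allyl group) must already be complete. The aldol must use a substituted, less acidic α-carbon in a polyketone that can also cyclise through oxygen to a pyranone. Closing the pyran ring of A1 needs acid in the presence of the acid-sensitive 1,1-dimethylallyl group and the silyl ethers.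
- Comparison: the chosen plan cuts the molecule in the middle and this one near one end, so it would be more linear and longer. Both rely on a reactive intermediate with a competing self-reaction. It is the better plan on one point: the furan is aromatic throughout, so no dehydrogenation and no C3 versus C4' selectivity arise. After the key step it is equal, with two steps to the target.

Alternative 2: The cut is C3a–C4, which takes the phloroglucinol ring back to the cyclobutenone A4 (racemic quaternary carbon, lost in the reaction). Heating A4 in toluene would open the four-membered ring to a vinylketene, which would close onto C3 of the furan and tautomerise to the phenol A3.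
- In favour: the benzene ring would be formed with all four substituents in place, with no aromatic substitution regiochemistry. The step needs no reagent. The tertiary allyl group would sit on an sp3 carbon beforehand, where an ester-enolate (Ireland–Claisen) rearrangement could place it without any ortho/para question; on this point it is better than the aromatic Claisen step of the chosen plan. It is also better in delivering the benzofuran oxidation level directly.
- Against: A4 has a quaternary ring carbon bonded to a second quaternary carbon and would have to come from a [2+2] reaction of a very hindered ketene. The ring opening must turn the furyl group inward. The vinylketene has the pendant vinyl group as an internal trap. The furan–chroman bond would need a halogen or boron at C5', harder to place than the carboxyl carbon used in the chosen plan. Telling the C4 and C6 oxygens apart in A3 gains nothing, since both end as free phenols.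
- Comparison: the chroman would be attached before the ring is built, so the plan is less convergent and would be longer.

Alternative 3: The cut is C4'–C3' and O1'–C2', the pyran ring, leading back to the ortho-hydroxybenzyl alcohol A6 and 2-methylpropene A7. Thermolysis of A6 in excess A7 in a sealed tube would expel water to give an ortho-quinone methide on the resorcinol ring. This would add the alkene in a [4+2] cycloaddition, with oxygen going to the tertiary carbon, to give A5, which is the same compound as 24.
- In favour: the last ring would come late from a C4 feedstock, the regiochemistry of the cycloaddition is electronically clear, and no acid is needed. From A5 one step reaches the target, one fewer than from 23, which is a point on which it is better.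
- Against: A7 is an unactivated alkene and a poor partner for a quinone methide, so self-condensation would weigh more heavily than in the chosen plan, where the partner is a carbanion. Pressure and high temperature are needed. A6 requires that the two resorcinol oxygens be told apart, and that the benzofuran first be built by another method onto an aryl group with two ortho substituents. The hard half of the molecule is therefore postponed and not solved.
- Comparison: the two plans are equal in the type of reactive intermediate and in protecting groups. The chosen plan spends the quinone methide on joining the halves and this one on finishing one half, and its overall step count would not be lower.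

Key step: step 12

## Route

Step 1
Reactants: 1 2,4,6-trihydroxybenzaldehyde; 2 3-methylbut-2-en-1-ol
Product: 3 2,6-dihydroxy-4-[(3-methylbut-2-en-1-yl)oxy]benzaldehyde
Conditions: PPh3, DIAD, THF, 0 °C to rt (1 equiv each)
Reagents that add atoms: none
Why: Mitsunobu etherification; the C4 hydroxyl is the most acidic and the only one not hydrogen-bonded to the formyl oxygen, so it should react first, and the neutral conditions give O-alkylation at the primary allylic carbon without C-prenylation.

Step 2
Reactants: 3 2,6-dihydroxy-4-[(3-methylbut-2-en-1-yl)oxy]benzaldehyde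
Product: 4 2,4,6-trihydroxy-3-(2-methylbut-3-en-2-yl)benzaldehyde
Conditions: PhNEt2, 180 °C, Ar, short reaction time
Reagents that add atoms: none
Why: Aromatic Claisen rearrangement ([3,3]-sigmatropic) with allylic inversion turns the prenyl ether into the 1,1-dimethylallyl group on the ortho carbon; the two ortho positions are equivalent by symmetry and the para position is the formyl-bearing carbon, so no regiochemical choice and no productive para shift exist, and the amine solvent speeds enolisation of the dienone.

Step 3
Reactants: 4 2,4,6-trihydroxy-3-(2-methylbut-3-en-2-yl)benzaldehyde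
Product: 5 2-hydroxy-3-(2-methylbut-3-en-2-yl)-4,6-bis(TBSO)benzaldehyde
Conditions: TBSCl (2.1 equiv), imidazole, DMF, 0 °C to rt
Reagents that add atoms: tert-butyldimethylsilyl chloride, CC(C)(C)[Si](C)(C)Cl
Why: Silyl ether formation; the C2 hydroxyl is both locked in a hydrogen bond to the formyl oxygen and flanked by the quaternary carbon, so two equivalents should cap the C4 and C6 hydroxyls and leave exactly the hydroxyl that becomes O1.

Step 4
Reactants: 5 2-hydroxy-3-(2-methylbut-3-en-2-yl)-4,6-bis(TBSO)benzaldehyde
Product: 8 2-(2-methylbut-3-en-2-yl)-6-[(4-methylbenzenesulfonyl)methyl]-3,5-bis(TBSO)phenol, via benzyl alcohol 6 (not isolated), via benzylic cation 7 (not isolated)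
Conditions: NaBH4, THF/EtOH, 0 °C; acetone quench; then TolSO2Na, HCO2H, THF/H2O, rt
Reagents that add atoms: sodium 4-methylbenzenesulfinate, Cc1ccc(cc1)S(=O)[O-].[Na+]
Why: Borohydride reduction gives 6; once excess hydride is destroyed, mild acid protonates the benzylic hydroxyl, which leaves as water to give cation 7 (stabilised by the ortho hydroxyl and the ortho and para silyloxy groups; under acid the ionised species is this cation and not the neutral quinone methide), and sulfinate captures it through sulfur (SN1-type substitution), the usual way to 2-(sulfonylmethyl)phenols; formic acid is too weak to cleave aryl silyl ethers or protonate the monosubstituted alkene.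

Step 5
Reactants: 9 methyl 3,5-dimethoxybenzoate
Product: 10 methyl 2-bromo-3,5-dimethoxybenzoate
Conditions: NBS, MeCN, 0 °C to rt
Reagents that add atoms: N-bromosuccinimide, O=C1CCC(=O)N1Br
Why: Electrophilic aromatic bromination para to one methoxy group and ortho to the other; C2 is less hindered than the position between the two methoxy groups, and the ester limits the reaction to one bromine.

Step 6
Reactants: 10 methyl 2-bromo-3,5-dimethoxybenzoate; 11 2-methylbut-3-en-2-ol
Product: 13 methyl 2-(3-hydroxy-3-methylbutyl)-3,5-dimethoxybenzoate, via alkylborane 12 (not isolated)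
Conditions: 11, 9-BBN, THF, 0 °C to rt; then 10, Pd(dppf)Cl2 (5 mol %), K3PO4, DMF/H2O, 60 °C
Reagents that add atoms: none
Why: 9-BBN adds anti-Markovnikov to the monosubstituted alkene (the tertiary hydroxyl reacts only slowly) and primary alkylborane 12 enters a B-alkyl Suzuki–Miyaura coupling; the ortho ester helps oxidative addition to zerovalent palladium and the wide-bite-angle dppf ligand favours reductive elimination over β-hydride elimination.

Step 7
Reactants: 13 methyl 2-(3-hydroxy-3-methylbutyl)-3,5-dimethoxybenzoate
Product: 15 methyl 7-hydroxy-2,2-dimethylchroman-5-carboxylate, via tertiary bromide 14 (not isolated)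
Conditions: BBr3 (4 equiv), CH2Cl2, −78 to 0 °C; MeOH quench, then 40 °C
Reagents that add atoms: none
Why: BBr3 cleaves both aryl methyl ethers and converts the tertiary alcohol into tertiary bromide 14; the C3 phenol, the only oxygen within reach of the side chain, then captures the tertiary cation (SN1, six-membered ring) to give the chroman, a cyclisation known to accompany demethylation of ortho-prenyl-type anisoles, and the HBr/MeOH of the quench re-esterifies any ester that was cleaved.

Step 8
Reactants: 15 methyl 7-hydroxy-2,2-dimethylchroman-5-carboxylate
Product: 16 methyl 7-(TBSO)-2,2-dimethylchroman-5-carboxylate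
Conditions: TBSCl, imidazole, DMF, rt
Reagents that add atoms: tert-butyldimethylsilyl chloride, CC(C)(C)[Si](C)(C)Cl
Why: Standard silylation of an unhindered phenol; the silyl ether keeps this oxygen from adding to the quinone methide in step 12 and comes off with the other two at the end.

Step 9
Reactants: 16 methyl 7-(TBSO)-2,2-dimethylchroman-5-carboxylate
Product: 17 [7-(TBSO)-2,2-dimethylchroman-5-yl]methanol
Conditions: i-Bu2AlH (2.5 equiv), CH2Cl2, −78 to 0 °C; aq. potassium sodium tartrate (KNaC4H4O6)
Reagents that add atoms: none
Why: Hydride reduction of the ester to the primary alcohol; at low temperature the aryl silyl ether and the chroman are inert.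

Step 10
Reactants: 17 [7-(TBSO)-2,2-dimethylchroman-5-yl]methanol
Product: 18 5-(bromomethyl)-7-(TBSO)-2,2-dimethylchroman
Conditions: CBr4, PPh3, CH2Cl2, 0 °C
Reagents that add atoms: carbon tetrabromide, BrC(Br)(Br)Br
Why: Appel bromination under neutral conditions spares the aryl silyl ether; with only meta oxygen donors the benzylic bromide should be stable enough to handle.

Step 11
Reactants: 18 5-(bromomethyl)-7-(TBSO)-2,2-dimethylchroman
Product: 19 {[7-(TBSO)-2,2-dimethylchroman-5-yl]methyl}dimethylsulfonium bromide
Conditions: Me2S (excess), acetone, rt, dark; precipitation with Et2O, used promptly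
Reagents that add atoms: dimethyl sulfide, CSC
Why: SN2 alkylation of the sulfide by the benzylic bromide; the salt separates from the medium, which limits the reverse attack of bromide.

Step 12
Reactants: 8 2-(2-methylbut-3-en-2-yl)-6-[(4-methylbenzenesulfonyl)methyl]-3,5-bis(TBSO)phenol; 19 {[7-(TBSO)-2,2-dimethylchroman-5-yl]methyl}dimethylsulfonium bromide
Product: 23 2-[7-(TBSO)-2,2-dimethylchroman-5-yl]-7-(2-methylbut-3-en-2-yl)-4,6-bis(TBSO)-2,3-dihydrobenzofuran (racemic), via ortho-quinone methide 20 (not isolated), via sulfonium ylide 21 (not isolated), via betaine 22 (not isolated)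
Conditions: Cs2CO3 (3 equiv), 4 Å molecular sieves, MeCN/CH2Cl2, 0 °C to rt; 8 added slowly to 19 (1.3 equiv) and base
Reagents that add atoms: none
Why: Carbonate deprotonates the phenol of 8, which expels p-toluenesulfinate by 1,4-elimination to give 20, and the same base keeps a small stationary concentration of benzylic ylide 21 from 19, whose C–H acidity is close to that of a phenol. The ylide carbon adds to the unsubstituted exocyclic methylene of 20 (conjugate addition, C2–C3 bond), restoring the aromatic phenoxide in betaine 22. The phenoxide then displaces dimethyl sulfide at the benzylic carbon in a 5-exo-tet substitution (O1–C2 bond), closing the dihydrofuran ring. The closest known reaction type is the base-mediated formal [4+1] annulation of ortho-quinone methides from 2-(sulfonylalkyl)phenols with sulfonium ylides to 2-substituted 2,3-dihydrobenzofurans. The one new stereocentre, C2, has no controlling element and forms as a racemate, which is of no consequence because step 13 removes it. The selectivity needed is cross-reaction over self-condensation of 20: slow addition of 8 to an excess of 19 over the heterogeneous base keeps 20 dilute beside the ylide, reversible re-addition of sulfinate acts as a reservoir, and the two silyloxy donors temper the electrophilicity of 20. The medium is anhydrous and basic throughout, so the aryl silyl ethers and the alkene on its quaternary carbon remain spectators.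

Step 13
Reactants: 23 2-[7-(TBSO)-2,2-dimethylchroman-5-yl]-7-(2-methylbut-3-en-2-yl)-4,6-bis(TBSO)-2,3-dihydrobenzofuran
Product: 24 2-[7-(TBSO)-2,2-dimethylchroman-5-yl]-7-(2-methylbut-3-en-2-yl)-4,6-bis(TBSO)benzofuran
Conditions: DDQ (1.05 equiv), 1,4-dioxane, rt to 60 °C
Reagents that add atoms: none
Why: DDQ abstracts hydride from C3 to give a benzylic cation stabilised by O1 and two silyloxy groups, and loss of the C2 proton makes the furan aromatic (the known dehydrogenation of 2-aryl-2,3-dihydrobenzofurans); the alkene has no allylic hydrogen, and C4' of the chroman, with fewer donors and no aromatisation to gain, should react more slowly when the oxidant is limited to one equivalent.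

Step 14
Reactants: 24 2-[7-(TBSO)-2,2-dimethylchroman-5-yl]-7-(2-methylbut-3-en-2-yl)-4,6-bis(TBSO)benzofuran
Product: 25 2-(7-hydroxy-2,2-dimethylchroman-5-yl)-7-(2-methylbut-3-en-2-yl)benzofuran-4,6-diol
Conditions: Bu4NF (3.3 equiv), AcOH (3.3 equiv), THF, 0 °C, Ar
Reagents that add atoms: none
Why: Fluoride cleaves the three aryl silyl ethers (strong Si–F bond); acetic acid buffers the phenoxides against air oxidation, and the absence of strong acid keeps the C6 hydroxyl from adding across the neighbouring alkene.

## Compound list

1 | 2,4,6-trihydroxybenzaldehyde | O=Cc1c(O)cc(O)cc1O | starting material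
2 | 3-methylbut-2-en-1-ol | CC(C)=CCO | starting material
3 | 2,6-dihydroxy-4-[(3-methylbut-2-en-1-yl)oxy]benzaldehyde | O=Cc1c(O)cc(OCC=C(C)C)cc1O | intermediate
4 | 2,4,6-trihydroxy-3-(2-methylbut-3-en-2-yl)benzaldehyde | O=Cc1c(O)cc(O)c(C(C)(C)C=C)c1O | intermediate
5 | 2-hydroxy-3-(2-methylbut-3-en-2-yl)-4,6-bis(TBSO)benzaldehyde | O=Cc1c(O[Si](C)(C)C(C)(C)C)cc(O[Si](C)(C)C(C)(C)C)c(C(C)(C)C=C)c1O | intermediate
6 | 2-(hydroxymethyl)-6-(2-methylbut-3-en-2-yl)-3,5-bis(TBSO)phenol (benzyl alcohol, not isolated) | OCc1c(O[Si](C)(C)C(C)(C)C)cc(O[Si](C)(C)C(C)(C)C)c(C(C)(C)C=C)c1O | intermediate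
7 | [2-hydroxy-3-(2-methylbut-3-en-2-yl)-4,6-bis(TBSO)phenyl]methylium (benzylic cation, not isolated) | C=CC(C)(C)c1c(O)c([CH2+])c(O[Si](C)(C)C(C)(C)C)cc1O[Si](C)(C)C(C)(C)C | intermediate
8 | 2-(2-methylbut-3-en-2-yl)-6-[(4-methylbenzenesulfonyl)methyl]-3,5-bis(TBSO)phenol | Cc1ccc(cc1)S(=O)(=O)Cc1c(O)c(C(C)(C)C=C)c(O[Si](C)(C)C(C)(C)C)cc1O[Si](C)(C)C(C)(C)C | intermediate
9 | methyl 3,5-dimethoxybenzoate | COC(=O)c1cc(OC)cc(OC)c1 | starting material
10 | methyl 2-bromo-3,5-dimethoxybenzoate | COC(=O)c1cc(OC)cc(OC)c1Br | intermediate
11 | 2-methylbut-3-en-2-ol | C=CC(C)(C)O | starting material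
12 | 4-(9-borabicyclo[3.3.1]nonan-9-yl)-2-methylbutan-2-ol (alkylborane, not isolated) | CC(C)(O)CCB1C2CCCC1CCC2 | intermediate
13 | methyl 2-(3-hydroxy-3-methylbutyl)-3,5-dimethoxybenzoate | COC(=O)c1cc(OC)cc(OC)c1CCC(C)(C)O | intermediate
14 | methyl 2-(3-bromo-3-methylbutyl)-3,5-dihydroxybenzoate (tertiary bromide, not isolated) | COC(=O)c1cc(O)cc(O)c1CCC(C)(C)Br | intermediate
15 | methyl 7-hydroxy-2,2-dimethylchroman-5-carboxylate | COC(=O)c1cc(O)cc2c1CCC(C)(C)O2 | intermediate
16 | methyl 7-(TBSO)-2,2-dimethylchroman-5-carboxylate | COC(=O)c1cc(O[Si](C)(C)C(C)(C)C)cc2c1CCC(C)(C)O2 | intermediate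
17 | [7-(TBSO)-2,2-dimethylchroman-5-yl]methanol | OCc1cc(O[Si](C)(C)C(C)(C)C)cc2c1CCC(C)(C)O2 | intermediate
18 | 5-(bromomethyl)-7-(TBSO)-2,2-dimethylchroman | BrCc1cc(O[Si](C)(C)C(C)(C)C)cc2c1CCC(C)(C)O2 | intermediate
19 | {[7-(TBSO)-2,2-dimethylchroman-5-yl]methyl}dimethylsulfonium bromide | C[S+](C)Cc1cc(O[Si](C)(C)C(C)(C)C)cc2c1CCC(C)(C)O2.[Br-] | intermediate
20 | 6-methylidene-2-(2-methylbut-3-en-2-yl)-3,5-bis(TBSO)cyclohexa-2,4-dien-1-one (ortho-quinone methide, not isolated) | C=C1C(=O)C(C(C)(C)C=C)=C(O[Si](C)(C)C(C)(C)C)C=C1O[Si](C)(C)C(C)(C)C | intermediate
21 | dimethylsulfonium [7-(TBSO)-2,2-dimethylchroman-5-yl]methanide (ylide, not isolated) | C[S+](C)[CH-]c1cc(O[Si](C)(C)C(C)(C)C)cc2c1CCC(C)(C)O2 | intermediate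
22 | 2-{2-(dimethylsulfonio)-2-[7-(TBSO)-2,2-dimethylchroman-5-yl]ethyl}-6-(2-methylbut-3-en-2-yl)-3,5-bis(TBSO)phenolate (racemic betaine, not isolated) | C=CC(C)(C)c1c([O-])c(CC([S+](C)C)c2cc(O[Si](C)(C)C(C)(C)C)cc3c2CCC(C)(C)O3)c(O[Si](C)(C)C(C)(C)C)cc1O[Si](C)(C)C(C)(C)C | intermediate
23 | 2-[7-(TBSO)-2,2-dimethylchroman-5-yl]-7-(2-methylbut-3-en-2-yl)-4,6-bis(TBSO)-2,3-dihydrobenzofuran (racemic at C2) | C=CC(C)(C)c1c(O[Si](C)(C)C(C)(C)C)cc(O[Si](C)(C)C(C)(C)C)c2c1OC(c1cc(O[Si](C)(C)C(C)(C)C)cc3c1CCC(C)(C)O3)C2 | intermediate
24 | 2-[7-(TBSO)-2,2-dimethylchroman-5-yl]-7-(2-methylbut-3-en-2-yl)-4,6-bis(TBSO)benzofuran | C=CC(C)(C)c1c(O[Si](C)(C)C(C)(C)C)cc(O[Si](C)(C)C(C)(C)C)c2cc(-c3cc(O[Si](C)(C)C(C)(C)C)cc4c3CCC(C)(C)O4)oc12 | intermediate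
25 | 2-(7-hydroxy-2,2-dimethylchroman-5-yl)-7-(2-methylbut-3-en-2-yl)benzofuran-4,6-diol (CNP0300714.0) | C=CC(C)(C)c1c(O)cc(O)c2cc(-c3cc(O)cc4c3CCC(C)(C)O4)oc12 | target

## Step count and least certain steps

Total: 14 steps. Longest linear sequence: 10 steps (9 to 25, steps 5–11 and 12–14); the other branch has 4 steps (1 to 8, steps 1–4).

Step 12 (key step). The most likely failure is self-condensation of the quinone methide, or O-alkylation of the phenoxide by the sulfonium salt, outrunning ylide addition. The benzylic sulfonium C–H is only marginally acidic towards carbonate and the ylide carbon is hindered by the ortho ring carbon C4a'. A [2,3]-sigmatropic (Sommelet–Hauser) drain of the ylide is the second risk. The fallback sets out from 8 and 17 and comes back at 24. It changes the one-carbon partner from an ylide to an ester carbonyl and moves the carbanion to C3. 8 is treated with PPh3 and Cs2CO3; the phosphine can be used in excess and needs no deprotonation equilibrium, and it captures the quinone methide as 2-(2-methylbut-3-en-2-yl)-3,5-bis(TBSO)-6-[(triphenylphosphonio)methyl]phenolate F1. 17 is oxidised (TEMPO, PhI(OAc)2, aqueous MeCN) to 7-(TBSO)-2,2-dimethylchroman-5-carboxylic acid F2. Carbodiimide coupling of F1 with F2 gives the O-aroyl ylide 2-(2-methylbut-3-en-2-yl)-3,5-bis(TBSO)-6-[(triphenylphosphoranylidene)methyl]phenyl 7-(TBSO)-2,2-dimethylchroman-5-carboxylate F3. In warm toluene F3 should close by intramolecular Wittig reaction on the ester carbonyl to give 24, so 23 and step 13 are by-passed.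

Step 13. The most likely failure is loss of site selectivity in the hydride abstraction. The oxidant may also attack C4' of the chroman (benzylic, activated by O1' and the para silyloxy group) and turn the pyran into a chromene, or oxidise 24 further once formed. The fallback sets out from 8 and 17 and comes back at 24. It assembles the furan at the benzofuran oxidation level, so no oxidant is needed. 17 is oxidised with MnO2 to 7-(TBSO)-2,2-dimethylchroman-5-carbaldehyde F4. Under N-heterocyclic carbene catalysis (thiazolium salt, Cs2CO3) the acyl anion equivalent of F4 adds to quinone methide 20 released from 8, giving 1-[7-(TBSO)-2,2-dimethylchroman-5-yl]-2-[2-hydroxy-3-(2-methylbut-3-en-2-yl)-4,6-bis(TBSO)phenyl]ethan-1-one F5. Cyclodehydration of F5 through its hemiketal (pyridinium p-toluenesulfonate, toluene) gives 24.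

Step 2. The most likely failure is secondary thermal reaction of the product at 180 °C: addition of the newly freed C4 hydroxyl across the vinyl group, the abnormal Claisen isomerisation of the ortho-(1,1-dimethylallyl)phenol, and cleavage of the ether with loss of isoprene. The fallback sets out from 3 and comes back at 4. It runs the rearrangement on a silylated substrate and captures the new phenol as it forms. 3 is converted with N,O-bis(trimethylsilyl)acetamide into 4-[(3-methylbut-2-en-1-yl)oxy]-2,6-bis(trimethylsilyloxy)benzaldehyde F6. Heating F6 with excess silylating agent gives 3-(2-methylbut-3-en-2-yl)-2,4,6-tris(trimethylsilyloxy)benzaldehyde F7, and methanolysis on work-up returns 4.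

Step 4. The most likely failure is over-reduction to the methyl compound (hydride capturing the ionised benzylic carbon if ionisation begins while borohydride is still present), migration of the neighbouring silyl group from the aryl oxygen to the new benzylic alkoxide during the reduction, or oligomerisation by attack of a second electron-rich ring on the benzylic cation before sulfinate adds. The fallback sets out from 5 and comes back at 8. It is hydride-free and delivers the sulfonyl group from within. 5 is condensed with p-toluenesulfonohydrazide to N'-[(E)-[2-hydroxy-3-(2-methylbut-3-en-2-yl)-4,6-bis(TBSO)phenyl]methylidene]-4-methylbenzenesulfonohydrazide F8. Heating F8 with K2CO3 in dioxane should give 8 through Bamford–Stevens-type loss of sulfinate to the diazo compound, protonation by the neighbouring phenol, loss of dinitrogen and recombination with sulfinate.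

Step 7. The most likely failure is incomplete ring closure (tertiary bromide or alkene surviving), intermolecular Friedel–Crafts alkylation by the tertiary cation, or partial cleavage of the methyl ester. The fallback sets out from 10 and comes back at 15. It separates demethylation, coupling and ring closure. 10 is demethylated with BBr3 to methyl 2-bromo-3,5-dihydroxybenzoate F9. B-alkyl Suzuki–Miyaura coupling of F9 with 12, with extra base for the phenols, gives methyl 3,5-dihydroxy-2-(3-hydroxy-3-methylbutyl)benzoate F10. Catalytic p-toluenesulfonic acid in toluene closes F10 to 15.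

## Further compounds

F1 | step 12 | 2-(2-methylbut-3-en-2-yl)-3,5-bis(TBSO)-6-[(triphenylphosphonio)methyl]phenolate | C=CC(C)(C)c1c([O-])c(C[P+](c2ccccc2)(c2ccccc2)c2ccccc2)c(O[Si](C)(C)C(C)(C)C)cc1O[Si](C)(C)C(C)(C)C
F2 | step 12 | 7-(TBSO)-2,2-dimethylchroman-5-carboxylic acid | OC(=O)c1cc(O[Si](C)(C)C(C)(C)C)cc2c1CCC(C)(C)O2
F3 | step 12 | 2-(2-methylbut-3-en-2-yl)-3,5-bis(TBSO)-6-[(triphenylphosphoranylidene)methyl]phenyl 7-(TBSO)-2,2-dimethylchroman-5-carboxylate | C=CC(C)(C)c1c(OC(=O)c2cc(O[Si](C)(C)C(C)(C)C)cc3c2CCC(C)(C)O3)c(C=P(c2ccccc2)(c2ccccc2)c2ccccc2)c(O[Si](C)(C)C(C)(C)C)cc1O[Si](C)(C)C(C)(C)C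
F4 | step 13 | 7-(TBSO)-2,2-dimethylchroman-5-carbaldehyde | O=Cc1cc(O[Si](C)(C)C(C)(C)C)cc2c1CCC(C)(C)O2
F5 | step 13 | 1-[7-(TBSO)-2,2-dimethylchroman-5-yl]-2-[2-hydroxy-3-(2-methylbut-3-en-2-yl)-4,6-bis(TBSO)phenyl]ethan-1-one | C=CC(C)(C)c1c(O)c(CC(=O)c2cc(O[Si](C)(C)C(C)(C)C)cc3c2CCC(C)(C)O3)c(O[Si](C)(C)C(C)(C)C)cc1O[Si](C)(C)C(C)(C)C
F6 | step 2 | 4-[(3-methylbut-2-en-1-yl)oxy]-2,6-bis(trimethylsilyloxy)benzaldehyde | O=Cc1c(O[Si](C)(C)C)cc(OCC=C(C)C)cc1O[Si](C)(C)C
F7 | step 2 | 3-(2-methylbut-3-en-2-yl)-2,4,6-tris(trimethylsilyloxy)benzaldehyde | O=Cc1c(O[Si](C)(C)C)cc(O[Si](C)(C)C)c(C(C)(C)C=C)c1O[Si](C)(C)C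
F8 | step 4 | N'-[(E)-[2-hydroxy-3-(2-methylbut-3-en-2-yl)-4,6-bis(TBSO)phenyl]methylidene]-4-methylbenzenesulfonohydrazide | Cc1ccc(cc1)S(=O)(=O)N/N=C/c1c(O[Si](C)(C)C(C)(C)C)cc(O[Si](C)(C)C(C)(C)C)c(C(C)(C)C=C)c1O
F9 | step 7 | methyl 2-bromo-3,5-dihydroxybenzoate | COC(=O)c1cc(O)cc(O)c1Br
F10 | step 7 | methyl 3,5-dihydroxy-2-(3-hydroxy-3-methylbutyl)benzoate | COC(=O)c1cc(O)cc(O)c1CCC(C)(C)O
A1 | alternative 1 | 5-[7-(2-methylbut-3-en-2-yl)-4,6-bis(TBSO)benzofuran-2-yl]-4-(3-methylbut-2-en-1-yl)benzene-1,3-diol | C=CC(C)(C)c1c(O[Si](C)(C)C(C)(C)C)cc(O[Si](C)(C)C(C)(C)C)c2cc(-c3cc(O)cc(O)c3CC=C(C)C)oc12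
A2 | alternative 1 | 9-methyl-1-[7-(2-methylbut-3-en-2-yl)-4,6-bis(TBSO)benzofuran-2-yl]dec-8-ene-1,3,5-trione | C=CC(C)(C)c1c(O[Si](C)(C)C(C)(C)C)cc(O[Si](C)(C)C(C)(C)C)c2cc(C(=O)CC(=O)CC(=O)CCC=C(C)C)oc12
A3 | alternative 2 | 7-(2-methylbut-3-en-2-yl)-6-(triisopropylsilyloxy)-2-[7-(TBSO)-2,2-dimethylchroman-5-yl]benzofuran-4-ol | C=CC(C)(C)c1c(O[Si](C(C)C)(C(C)C)C(C)C)cc(O)c2cc(-c3cc(O[Si](C)(C)C(C)(C)C)cc4c3CCC(C)(C)O4)oc12
A4 | alternative 2 | 4-{5-[7-(TBSO)-2,2-dimethylchroman-5-yl]furan-2-yl}-4-(2-methylbut-3-en-2-yl)-3-(triisopropylsilyloxy)cyclobut-2-en-1-one (racemic) | O=C1C=C(O[Si](C(C)C)(C(C)C)C(C)C)C1(C(C)(C)C=C)c1ccc(-c2cc(O[Si](C)(C)C(C)(C)C)cc3c2CCC(C)(C)O3)o1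
A5 | alternative 3 | 2-[7-(TBSO)-2,2-dimethylchroman-5-yl]-7-(2-methylbut-3-en-2-yl)-4,6-bis(TBSO)benzofuran (identical with 24) | C=CC(C)(C)c1c(O[Si](C)(C)C(C)(C)C)cc(O[Si](C)(C)C(C)(C)C)c2cc(-c3cc(O[Si](C)(C)C(C)(C)C)cc4c3CCC(C)(C)O4)oc12
A6 | alternative 3 | 2-(hydroxymethyl)-3-[7-(2-methylbut-3-en-2-yl)-4,6-bis(TBSO)benzofuran-2-yl]-5-(TBSO)phenol | C=CC(C)(C)c1c(O[Si](C)(C)C(C)(C)C)cc(O[Si](C)(C)C(C)(C)C)c2cc(-c3cc(O[Si](C)(C)C(C)(C)C)cc(O)c3CO)oc12
A7 | alternative 3 | 2-methylpropene | CC(C)=C
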